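**Assumption:** centres marked RS (the carbinol carbon of 17–21, C3 of 23 and 24) are carried as epimer mixtures because both are erased before the C3 centre is finally set; 3, 4, 32 and anhydrous ethereal H2O2 are taken as purchasable or made by standard drying.

## Retrosynthetic overview

1. The (E,E)-phenyldiene is added last, by Horner–Wadsworth–Emmons olefination of a C14 aldehyde acid with diethyl cinnamylphosphonate; the acid comes from an S-ethyl thioester.
2. Key C2–C3 bond: Mukaiyama aldol-type addition of the silyl ketene acetal of S-ethyl thioacetate to the peroxycarbenium ion of a 3-methoxy-1,2-dioxolane (TiCl4).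
3. Rings: a temporary oxetane is made first and opened by H2O2 with inversion (C5–OO bond); the 1,2-dioxolane, the only ring kept, is then closed by that hydroperoxide onto a methyl ketone.
4. The tertiary C5–O centre comes from Sharpless epoxidation and hydride opening of an E-allylic alcohol, itself from Negishi carboalumination of a terminal alkyne.
5. The C7 methyl centre comes from an Evans propargylation; the chain is attached by copper-catalysed Grignard–tosylate coupling.

## Route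

Step 1
Reactants: 1 6-bromohexan-1-ol
Product: 2 (6-bromohexyloxy)(tert-butyl)diphenylsilane
Conditions: t-BuPh2SiCl, imidazole, DMF, 0 °C → rt
Reagents that add atoms: tert-butyl(chloro)diphenylsilane, CC(C)(C)[Si](Cl)(c1ccccc1)c1ccccc1
Why: Imidazole-promoted O-silylation gives a primary TBDPS ether that survives every step up to step 20; no stereocentre is involved.

Step 2
Reactants: 3 (4R)-4-benzyl-3-propanoyl-1,3-oxazolidin-2-one; 4 3-bromo-1-(trimethylsilyl)prop-1-yne
Product: 5 (4R)-4-benzyl-3-[(2S)-2-methyl-5-(trimethylsilyl)pent-4-ynoyl]-1,3-oxazolidin-2-one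
Conditions: NaN(SiMe3)2, THF, −78 °C; then 4, −78 → −40 °C
Reagents that add atoms: none
Why: Evans asymmetric alkylation, in which the chelated Z-enolate is propargylated on the face opposite the benzyl group, sets the future C7 methyl centre (dr typically above 95:5).

Step 3
Reactants: 5 (4R)-4-benzyl-3-[(2S)-2-methyl-5-(trimethylsilyl)pent-4-ynoyl]-1,3-oxazolidin-2-one
Product: 6 (2S)-2-methyl-5-(trimethylsilyl)pent-4-yn-1-ol
Conditions: LiBH4, MeOH (1 equiv), Et2O, 0 °C
Reagents that add atoms: none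
Why: Reductive cleavage of the imide releases the auxiliary and gives the primary alcohol without touching the stereocentre or the silylalkyne.

Step 4
Reactants: 6 (2S)-2-methyl-5-(trimethylsilyl)pent-4-yn-1-ol
Product: 7 (2S)-2-methyl-5-(trimethylsilyl)pent-4-yn-1-yl 4-methylbenzenesulfonate
Conditions: TsCl, Et3N, DMAP (cat.), CH2Cl2, 0 °C → rt
Reagents that add atoms: 4-methylbenzenesulfonyl chloride, Cc1ccc(cc1)S(Cl)(=O)=O
Why: Sulfonylation turns the primary alcohol into a leaving group for the coupling; the stereocentre is not involved.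

Step 5
Reactants: 2 (6-bromohexyloxy)(tert-butyl)diphenylsilane; 7 (2S)-2-methyl-5-(trimethylsilyl)pent-4-yn-1-yl 4-methylbenzenesulfonate
Product: 9 tert-butyl{[(8R)-8-methyl-11-(trimethylsilyl)undec-10-yn-1-yl]oxy}diphenylsilane, via alkylmagnesium bromide 8 (not isolated)
Conditions: 2, Mg, THF, 50 °C; then 7, Li2CuCl4 (5 mol%), THF, −78 °C → rt
Reagents that add atoms: magnesium, [Mg] (kept only in intermediate 8)
Why: Kochi-type copper-catalysed sp3–sp3 coupling of a primary Grignard reagent with a primary tosylate builds the chain; the stereocentre is beta to the reacting carbon and unchanged (the descriptor changes from S to R only through CIP priorities).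

Step 6
Reactants: 9 tert-butyl{[(8R)-8-methyl-11-(trimethylsilyl)undec-10-yn-1-yl]oxy}diphenylsilane
Product: 10 tert-butyl{[(8R)-8-methylundec-10-yn-1-yl]oxy}diphenylsilane
Conditions: K2CO3 (cat.), MeOH, rt
Reagents that add atoms: none
Why: Methoxide-mediated protodesilylation frees the terminal alkyne while the TBDPS ether is stable.

Step 7
Reactants: 10 tert-butyl{[(8R)-8-methylundec-10-yn-1-yl]oxy}diphenylsilane
Product: 13 (2E,5R)-12-(tert-butyldiphenylsilyloxy)-3,5-dimethyldodec-2-en-1-ol, via alkenyldimethylalane 11 (not isolated), via lithium alkenyl(butyl)dimethylaluminate 12 (not isolated)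
Conditions: AlMe3 (3 equiv), Cp2ZrCl2 (0.25 equiv), CH2Cl2, 0 °C → rt; volatiles removed; n-BuLi, THF/hexane, −78 °C; (CH2O)n, −78 °C → rt
Reagents that add atoms: trimethylaluminium, C[Al](C)C; formaldehyde (from paraformaldehyde), C=O; n-butyllithium, CCCC[Li] (butyl kept only in intermediate 12)
Why: Negishi zirconium-catalysed carboalumination adds Me and Al syn with Al on the terminal carbon, and hydroxymethylation of the alanate proceeds with retention, giving the E-trisubstituted allylic alcohol.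

Step 8
Reactants: 13 (2E,5R)-12-(tert-butyldiphenylsilyloxy)-3,5-dimethyldodec-2-en-1-ol
Product: 14 {(2S,3S)-3-[(2R)-9-(tert-butyldiphenylsilyloxy)-2-methylnonyl]-3-methyloxiran-2-yl}methanol
Conditions: Ti(OiPr)4 (10 mol%), L-(+)-diethyl tartrate (12 mol%), t-BuOOH (2 equiv), 4 Å MS, CH2Cl2, −20 °C
Reagents that add atoms: tert-butyl hydroperoxide, CC(C)(C)OO
Why: Sharpless asymmetric epoxidation under reagent control (same sense as geraniol with the L-tartrate) gives the (2S,3S)-epoxide and so sets the tertiary C–O centre (about 95:5; the minor isomer is a diastereomer and is removed by chromatography).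

Step 9
Reactants: 14 {(2S,3S)-3-[(2R)-9-(tert-butyldiphenylsilyloxy)-2-methylnonyl]-3-methyloxiran-2-yl}methanol
Product: 15 (3S,5R)-12-(tert-butyldiphenylsilyloxy)-3,5-dimethyldodecane-1,3-diol
Conditions: NaAlH2(OCH2CH2OMe)2, THF, 0 °C → rt
Reagents that add atoms: none
Why: Hydroxyl-directed epoxide reduction delivers hydride intramolecularly to C2, giving the 1,3-diol with the tertiary carbinol configuration untouched.

Step 10
Reactants: 15 (3S,5R)-12-(tert-butyldiphenylsilyloxy)-3,5-dimethyldodecane-1,3-diol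
Product: 16 (3S,5R)-12-(tert-butyldiphenylsilyloxy)-3-hydroxy-3,5-dimethyldodecanal
Conditions: TEMPO (10 mol%), PhI(OAc)2 (1.1 equiv), CH2Cl2, rt; used crude
Reagents that add atoms: none
Why: Oxoammonium (TEMPO) oxidation is selective for the primary alcohol and leaves the tertiary alcohol and silyl ether alone.

Step 11
Reactants: 16 (3S,5R)-12-(tert-butyldiphenylsilyloxy)-3-hydroxy-3,5-dimethyldodecanal
Product: 17 (2RS,4S,6R)-13-(tert-butyldiphenylsilyloxy)-4,6-dimethyltridecane-2,4-diol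
Conditions: MeMgBr (3 equiv), Et2O/THF, −78 → 0 °C (aldehyde added to the reagent)
Reagents that add atoms: methylmagnesium bromide, C[Mg]Br
Why: Grignard addition installs the future C3 methyl group; the new carbinol centre is uncontrolled, which does not matter because it becomes a ketone in step 15.

Step 12
Reactants: 17 (2RS,4S,6R)-13-(tert-butyldiphenylsilyloxy)-4,6-dimethyltridecane-2,4-diol
Product: 19 (2S,4RS)-2-[(2R)-9-(tert-butyldiphenylsilyloxy)-2-methylnonyl]-2,4-dimethyloxetane, via secondary mesylate 18 (not isolated)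
Conditions: MsCl (1.1 equiv), Et3N, CH2Cl2, −20 °C; then KOtBu, THF, 0 °C → rt
Reagents that add atoms: methanesulfonyl chloride, CS(Cl)(=O)=O (kept only in intermediate 18)
Why: Selective sulfonylation of the secondary OH followed by intramolecular Williamson etherification (4-exo-tet SN2 by the tertiary alkoxide) closes the oxetane with retention at the tertiary C–O centre.

Step 13
Reactants: 19 (2S,4RS)-2-[(2R)-9-(tert-butyldiphenylsilyloxy)-2-methylnonyl]-2,4-dimethyloxetane
Product: 20 (2RS,4R,6R)-13-(tert-butyldiphenylsilyloxy)-4-hydroperoxy-4,6-dimethyltridecan-2-ol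
Conditions: anhydrous H2O2 in Et2O (10 equiv), Me3SiOTf (0.3 equiv), Et2O, −78 → 0 °C
Reagents that add atoms: hydrogen peroxide, OO
Why: Lewis acid-promoted perhydrolysis opens the activated oxetane at its tertiary carbon in a borderline SN2 process with inversion, setting the C5 peroxy centre as R.

Step 14
Reactants: 20 (2RS,4R,6R)-13-(tert-butyldiphenylsilyloxy)-4-hydroperoxy-4,6-dimethyltridecan-2-ol
Product: 21 (2RS,4R,6R)-13-(tert-butyldiphenylsilyloxy)-4,6-dimethyl-4-[(triethylsilyl)peroxy]tridecan-2-ol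
Conditions: Et3SiCl (1.05 equiv), imidazole, CH2Cl2, −40 °C
Reagents that add atoms: chlorotriethylsilane, CC[Si](Cl)(CC)CC
Why: Chemoselective silylation: the OOH group is more acidic and less hindered than the secondary OH, so it is protected first as the silyl peroxide.

Step 15
Reactants: 21 (2RS,4R,6R)-13-(tert-butyldiphenylsilyloxy)-4,6-dimethyl-4-[(triethylsilyl)peroxy]tridecan-2-ol
Product: 22 (4R,6R)-13-(tert-butyldiphenylsilyloxy)-4,6-dimethyl-4-[(triethylsilyl)peroxy]tridecan-2-one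
Conditions: Dess–Martin periodinane, NaHCO3, CH2Cl2, 0 °C → rt
Reagents that add atoms: none
Why: Dess–Martin oxidation under buffered neutral conditions gives the methyl ketone; the tertiary silyl peroxide has no alpha hydrogen and is inert.

Step 16
Reactants: 22 (4R,6R)-13-(tert-butyldiphenylsilyloxy)-4,6-dimethyl-4-[(triethylsilyl)peroxy]tridecan-2-one
Product: 24 (3RS,5R)-5-[(2R)-9-(tert-butyldiphenylsilyloxy)-2-methylnonyl]-3-methoxy-3,5-dimethyl-1,2-dioxolane, via dioxolanol 23 (not isolated)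
Conditions: TsOH·H2O (5 mol%), MeOH/CH2Cl2, 0 °C → rt
Reagents that add atoms: methanol, CO
Why: Acid methanolysis removes the triethylsilyl group, the hydroperoxide adds to the ketone to close the 1,2-dioxolane (peroxyhemiketal), and ketalisation exchanges OH for OMe; C3 is a mixture that converges in step 18.

Step 17
Reactants: 25 S-ethyl ethanethioate
Product: 26 {[1-(ethylsulfanyl)ethenyl]oxy}trimethylsilane
Conditions: LiN(iPr)2, THF, −78 °C; Me3SiCl, −78 °C → rt; distilled
Reagents that add atoms: chlorotrimethylsilane, C[Si](C)(C)Cl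
Why: Kinetic enolisation and O-silylation of the thioester give the silyl ketene acetal nucleophile.

Step 18
Reactants: 24 (3RS,5R)-5-[(2R)-9-(tert-butyldiphenylsilyloxy)-2-methylnonyl]-3-methoxy-3,5-dimethyl-1,2-dioxolane; 26 {[1-(ethylsulfanyl)ethenyl]oxy}trimethylsilane
Product: 27 S-ethyl {(3S,5R)-5-[(2R)-9-(tert-butyldiphenylsilyloxy)-2-methylnonyl]-3,5-dimethyl-1,2-dioxolan-3-yl}ethanethioate
Conditions: TiCl4 (1.1 equiv), 26 (2.5 equiv), CH2Cl2, −78 °C, 30 min; NaHCO3 quench
Reagents that add atoms: none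
Why: Mukaiyama aldol-type fragment union: TiCl4 ionises the methoxy group to a ring peroxycarbenium ion that is trapped by the silyl ketene acetal; Me and CH2R at C5 give little facial bias, so C3 forms about 1:1 and the (3S,5R) trans isomer is isolated by chromatography or HPLC.

Step 19
Reactants: 27 S-ethyl {(3S,5R)-5-[(2R)-9-(tert-butyldiphenylsilyloxy)-2-methylnonyl]-3,5-dimethyl-1,2-dioxolan-3-yl}ethanethioate
Product: 29 {(3S,5R)-5-[(2R)-9-(tert-butyldiphenylsilyloxy)-2-methylnonyl]-3,5-dimethyl-1,2-dioxolan-3-yl}acetic acid, via peroxy acid 28 (not isolated)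
Conditions: LiOH, 30% H2O2, THF/H2O, 0 °C; Na2SO3; then 1 M HCl
Reagents that add atoms: hydrogen peroxide, OO (as LiOOH; one oxygen stays as the acid OH)
Why: Perhydrolysis of the thioester by the weakly basic LiOOH avoids enolate formation and retro-oxa-Michael opening of the peroxide, and sulfite reduces the peracid; no alkene is present yet.

Step 20
Reactants: 29 {(3S,5R)-5-[(2R)-9-(tert-butyldiphenylsilyloxy)-2-methylnonyl]-3,5-dimethyl-1,2-dioxolan-3-yl}acetic acid
Product: 30 {(3S,5R)-5-[(2R)-9-hydroxy-2-methylnonyl]-3,5-dimethyl-1,2-dioxolan-3-yl}acetic acid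
Conditions: HF·pyridine, pyridine, THF, 0 °C → rt
Reagents that add atoms: none
Why: Fluoride-mediated desilylation under buffered, non-basic conditions is tolerated by the dialkyl peroxide and the acid.

Step 21
Reactants: 30 {(3S,5R)-5-[(2R)-9-hydroxy-2-methylnonyl]-3,5-dimethyl-1,2-dioxolan-3-yl}acetic acid
Product: 31 {(3S,5R)-3,5-dimethyl-5-[(2R)-2-methyl-9-oxononyl]-1,2-dioxolan-3-yl}acetic acid
Conditions: Dess–Martin periodinane, NaHCO3, CH2Cl2, 0 °C; used at once
Reagents that add atoms: none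
Why: Dess–Martin oxidation gives the aldehyde without over-oxidation and without affecting the peroxide or the acid.

Step 22
Reactants: 31 {(3S,5R)-3,5-dimethyl-5-[(2R)-2-methyl-9-oxononyl]-1,2-dioxolan-3-yl}acetic acid; 32 diethyl [(2E)-3-phenylprop-2-en-1-yl]phosphonate
Product: 33 {(3S,5R)-3,5-dimethyl-5-[(2R,9E,11E)-2-methyl-12-phenyldodeca-9,11-dien-1-yl]-1,2-dioxolan-3-yl}acetic acid
Conditions: 32 (2.2 equiv), LiN(SiMe3)2 (2.2 equiv), THF, −78 °C; then 31, −78 °C → rt; 1 M HCl; reverse-phase HPLC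
Reagents that add atoms: none
Why: Horner–Wadsworth–Emmons olefination with the allylic phosphonate anion forms the new C=C bond E-selectively while the cinnamyl E bond is retained; the first equivalent of anion makes the carboxylate, which cannot enolise to open the peroxide.

## Compound list

1 | 6-bromohexan-1-ol | OCCCCCCBr | starting material
2 | (6-bromohexyloxy)(tert-butyl)diphenylsilane | BrCCCCCCO[Si](c1ccccc1)(c1ccccc1)C(C)(C)C | intermediate
3 | (4R)-4-benzyl-3-propanoyl-1,3-oxazolidin-2-one | CCC(=O)N1[C@H](Cc2ccccc2)COC1=O | starting material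
4 | 3-bromo-1-(trimethylsilyl)prop-1-yne | C[Si](C)(C)C#CCBr | starting material
5 | (4R)-4-benzyl-3-[(2S)-2-methyl-5-(trimethylsilyl)pent-4-ynoyl]-1,3-oxazolidin-2-one | C[C@H](C(=O)N1[C@H](Cc2ccccc2)COC1=O)CC#C[Si](C)(C)C | intermediate
6 | (2S)-2-methyl-5-(trimethylsilyl)pent-4-yn-1-ol | C[C@H](CO)CC#C[Si](C)(C)C | intermediate
7 | (2S)-2-methyl-5-(trimethylsilyl)pent-4-yn-1-yl 4-methylbenzenesulfonate | C[C@H](COS(=O)(=O)c1ccc(C)cc1)CC#C[Si](C)(C)C | intermediate
8 | [6-(tert-butyldiphenylsilyloxy)hexyl]magnesium bromide | Br[Mg]CCCCCCO[Si](c1ccccc1)(c1ccccc1)C(C)(C)C | intermediate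
9 | tert-butyl{[(8R)-8-methyl-11-(trimethylsilyl)undec-10-yn-1-yl]oxy}diphenylsilane | C[C@H](CCCCCCCO[Si](c1ccccc1)(c1ccccc1)C(C)(C)C)CC#C[Si](C)(C)C | intermediate
10 | tert-butyl{[(8R)-8-methylundec-10-yn-1-yl]oxy}diphenylsilane | C[C@H](CCCCCCCO[Si](c1ccccc1)(c1ccccc1)C(C)(C)C)CC#C | intermediate
11 | [(1E,4R)-11-(tert-butyldiphenylsilyloxy)-2,4-dimethylundec-1-en-1-yl]dimethylalane | C[C@H](CCCCCCCO[Si](c1ccccc1)(c1ccccc1)C(C)(C)C)C/C(C)=C/[Al](C)C | intermediate
12 | lithium butyl[(1E,4R)-11-(tert-butyldiphenylsilyloxy)-2,4-dimethylundec-1-en-1-yl]dimethylaluminate | C[C@H](CCCCCCCO[Si](c1ccccc1)(c1ccccc1)C(C)(C)C)C/C(C)=C/[Al-](C)(C)CCCC.[Li+] | intermediate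
13 | (2E,5R)-12-(tert-butyldiphenylsilyloxy)-3,5-dimethyldodec-2-en-1-ol | C[C@H](CCCCCCCO[Si](c1ccccc1)(c1ccccc1)C(C)(C)C)C/C(C)=C/CO | intermediate
14 | {(2S,3S)-3-[(2R)-9-(tert-butyldiphenylsilyloxy)-2-methylnonyl]-3-methyloxiran-2-yl}methanol | C[C@H](CCCCCCCO[Si](c2ccccc2)(c3ccccc3)C(C)(C)C)C[C@]1(C)O[C@H]1CO | intermediate
15 | (3S,5R)-12-(tert-butyldiphenylsilyloxy)-3,5-dimethyldodecane-1,3-diol | C[C@H](CCCCCCCO[Si](c1ccccc1)(c1ccccc1)C(C)(C)C)C[C@](C)(O)CCO | intermediate
16 | (3S,5R)-12-(tert-butyldiphenylsilyloxy)-3-hydroxy-3,5-dimethyldodecanal | C[C@H](CCCCCCCO[Si](c1ccccc1)(c1ccccc1)C(C)(C)C)C[C@](C)(O)CC=O | intermediate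
17 | (2RS,4S,6R)-13-(tert-butyldiphenylsilyloxy)-4,6-dimethyltridecane-2,4-diol | C[C@H](CCCCCCCO[Si](c1ccccc1)(c1ccccc1)C(C)(C)C)C[C@](C)(O)CC(C)O | intermediate
18 | (2RS,4S,6R)-13-(tert-butyldiphenylsilyloxy)-4-hydroxy-4,6-dimethyltridecan-2-yl methanesulfonate | C[C@H](CCCCCCCO[Si](c1ccccc1)(c1ccccc1)C(C)(C)C)C[C@](C)(O)CC(C)OS(C)(=O)=O | intermediate
19 | (2S,4RS)-2-[(2R)-9-(tert-butyldiphenylsilyloxy)-2-methylnonyl]-2,4-dimethyloxetane | C[C@H](CCCCCCCO[Si](c2ccccc2)(c3ccccc3)C(C)(C)C)C[C@@]1(C)CC(C)O1 | intermediate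
20 | (2RS,4R,6R)-13-(tert-butyldiphenylsilyloxy)-4-hydroperoxy-4,6-dimethyltridecan-2-ol | C[C@H](CCCCCCCO[Si](c1ccccc1)(c1ccccc1)C(C)(C)C)C[C@@](C)(OO)CC(C)O | intermediate
21 | (2RS,4R,6R)-13-(tert-butyldiphenylsilyloxy)-4,6-dimethyl-4-[(triethylsilyl)peroxy]tridecan-2-ol | C[C@H](CCCCCCCO[Si](c1ccccc1)(c1ccccc1)C(C)(C)C)C[C@@](C)(OO[Si](CC)(CC)CC)CC(C)O | intermediate
22 | (4R,6R)-13-(tert-butyldiphenylsilyloxy)-4,6-dimethyl-4-[(triethylsilyl)peroxy]tridecan-2-one | C[C@H](CCCCCCCO[Si](c1ccccc1)(c1ccccc1)C(C)(C)C)C[C@@](C)(OO[Si](CC)(CC)CC)CC(C)=O | intermediate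
23 | (3RS,5R)-5-[(2R)-9-(tert-butyldiphenylsilyloxy)-2-methylnonyl]-3,5-dimethyl-1,2-dioxolan-3-ol | C[C@H](CCCCCCCO[Si](c2ccccc2)(c3ccccc3)C(C)(C)C)C[C@]1(C)CC(C)(O)OO1 | intermediate
24 | (3RS,5R)-5-[(2R)-9-(tert-butyldiphenylsilyloxy)-2-methylnonyl]-3-methoxy-3,5-dimethyl-1,2-dioxolane | C[C@H](CCCCCCCO[Si](c2ccccc2)(c3ccccc3)C(C)(C)C)C[C@]1(C)CC(C)(OC)OO1 | intermediate
25 | S-ethyl ethanethioate | CC(=O)SCC | starting material
26 | {[1-(ethylsulfanyl)ethenyl]oxy}trimethylsilane | C=C(O[Si](C)(C)C)SCC | intermediate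
27 | S-ethyl {(3S,5R)-5-[(2R)-9-(tert-butyldiphenylsilyloxy)-2-methylnonyl]-3,5-dimethyl-1,2-dioxolan-3-yl}ethanethioate | C[C@H](CCCCCCCO[Si](c2ccccc2)(c3ccccc3)C(C)(C)C)C[C@]1(C)C[C@@](C)(CC(=O)SCC)OO1 | intermediate
28 | {(3S,5R)-5-[(2R)-9-(tert-butyldiphenylsilyloxy)-2-methylnonyl]-3,5-dimethyl-1,2-dioxolan-3-yl}ethaneperoxoic acid | C[C@H](CCCCCCCO[Si](c2ccccc2)(c3ccccc3)C(C)(C)C)C[C@]1(C)C[C@@](C)(CC(=O)OO)OO1 | intermediate
29 | {(3S,5R)-5-[(2R)-9-(tert-butyldiphenylsilyloxy)-2-methylnonyl]-3,5-dimethyl-1,2-dioxolan-3-yl}acetic acid | C[C@H](CCCCCCCO[Si](c2ccccc2)(c3ccccc3)C(C)(C)C)C[C@]1(C)C[C@@](C)(CC(=O)O)OO1 | intermediate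
30 | {(3S,5R)-5-[(2R)-9-hydroxy-2-methylnonyl]-3,5-dimethyl-1,2-dioxolan-3-yl}acetic acid | C[C@H](CCCCCCCO)C[C@]1(C)C[C@@](C)(CC(=O)O)OO1 | intermediate
31 | {(3S,5R)-3,5-dimethyl-5-[(2R)-2-methyl-9-oxononyl]-1,2-dioxolan-3-yl}acetic acid | C[C@H](CCCCCCC=O)C[C@]1(C)C[C@@](C)(CC(=O)O)OO1 | intermediate
32 | diethyl [(2E)-3-phenylprop-2-en-1-yl]phosphonate | CCOP(=O)(C/C=C/c1ccccc1)OCC | starting material
33 | {(3S,5R)-3,5-dimethyl-5-[(2R,9E,11E)-2-methyl-12-phenyldodeca-9,11-dien-1-yl]-1,2-dioxolan-3-yl}acetic acid | C[C@H](CCCCCC/C=C/C=C/c1ccccc1)C[C@]1(C)C[C@@](C)(CC(=O)O)OO1 | target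

## Step count

Total: 22 steps. Longest linear sequence: 20 steps (steps 2–16 and 18–22, starting from 3).

## Steps most likely to fail, with fallbacks

**Step 12 (oxetane closure).** The tertiary alkoxide can fragment in a Grob sense or the secondary mesylate can eliminate. The fallback sets out from 16 and comes back at 19, closing the ring electrophilically with no alkoxide and no leaving group on the secondary carbon. Wittig methylenation of 16 (Ph3PCH3Br, KOtBu, THF, −78 → 0 °C) gives the homoallylic tertiary alcohol (4R,6R)-13-(tert-butyldiphenylsilyloxy)-4,6-dimethyltridec-1-en-4-ol F1. 4-exo iodoetherification (I2, NaHCO3, MeCN, 0 °C) then gives (2S,4RS)-2-[(2R)-9-(tert-butyldiphenylsilyloxy)-2-methylnonyl]-4-(iodomethyl)-2-methyloxetane F2. Radical deiodination (Bu3SnH, AIBN, toluene, 80 °C) gives 19.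

**Step 13 (perhydrolysis of the oxetane).** Regiochemistry, incomplete inversion or low conversion could fail here. The fallback sets out from 17 and comes back at 27; it gives up control at C5 in exchange for a classical tertiary-alcohol perhydrolysis. Dess–Martin oxidation of 17 gives the hydroxy ketone (4S,6R)-13-(tert-butyldiphenylsilyloxy)-4-hydroxy-4,6-dimethyltridecan-2-one F3. 50% H2O2 with catalytic H2SO4 (Et2O, 0 °C) replaces the tertiary OH by OOH through an SN1 path and the product closes to (3RS,5RS)-5-[(2R)-9-(tert-butyldiphenylsilyloxy)-2-methylnonyl]-3,5-dimethyl-1,2-dioxolan-3-ol F4. TsOH/MeOH gives (3RS,5RS)-5-[(2R)-9-(tert-butyldiphenylsilyloxy)-2-methylnonyl]-3-methoxy-3,5-dimethyl-1,2-dioxolane F5. F5 is put through the conditions of step 18 and 27 is isolated from its three diastereomers by preparative HPLC, so at most a quarter of the material is usable.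

**Step 18 (peroxycarbenium aldol).** The silyl ketene acetal may be consumed by TiCl4, the peroxide may decompose, or the two C3 epimers of the thioester may not separate. The fallback sets out from 24 and comes back at 29, replacing the enolate nucleophile by an allylsilane and building the acid by oxidative cleavage. Hosomi–Sakurai-type allylation of 24 (allyltrimethylsilane, SnCl4, CH2Cl2, −78 °C) gives, after separation of the C3 epimers, (3R,5R)-5-[(2R)-9-(tert-butyldiphenylsilyloxy)-2-methylnonyl]-3,5-dimethyl-3-(prop-2-en-1-yl)-1,2-dioxolane F6. Ozonolysis (O3, CH2Cl2/MeOH, −78 °C; then PPh3) gives {(3S,5R)-5-[(2R)-9-(tert-butyldiphenylsilyloxy)-2-methylnonyl]-3,5-dimethyl-1,2-dioxolan-3-yl}acetaldehyde F7. Pinnick oxidation (NaClO2, NaH2PO4, 2-methylbut-2-ene, t-BuOH/H2O) gives 29.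

## Further compounds

F1 | step 12 | (4R,6R)-13-(tert-butyldiphenylsilyloxy)-4,6-dimethyltridec-1-en-4-ol | C[C@H](CCCCCCCO[Si](c1ccccc1)(c1ccccc1)C(C)(C)C)C[C@](C)(O)CC=C
F2 | step 12 | (2S,4RS)-2-[(2R)-9-(tert-butyldiphenylsilyloxy)-2-methylnonyl]-4-(iodomethyl)-2-methyloxetane | C[C@H](CCCCCCCO[Si](c2ccccc2)(c3ccccc3)C(C)(C)C)C[C@@]1(C)CC(CI)O1
F3 | step 13 | (4S,6R)-13-(tert-butyldiphenylsilyloxy)-4-hydroxy-4,6-dimethyltridecan-2-one | C[C@H](CCCCCCCO[Si](c1ccccc1)(c1ccccc1)C(C)(C)C)C[C@](C)(O)CC(C)=O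
F4 | step 13 | (3RS,5RS)-5-[(2R)-9-(tert-butyldiphenylsilyloxy)-2-methylnonyl]-3,5-dimethyl-1,2-dioxolan-3-ol | C[C@H](CCCCCCCO[Si](c2ccccc2)(c3ccccc3)C(C)(C)C)CC1(C)CC(C)(O)OO1
F5 | step 13 | (3RS,5RS)-5-[(2R)-9-(tert-butyldiphenylsilyloxy)-2-methylnonyl]-3-methoxy-3,5-dimethyl-1,2-dioxolane | C[C@H](CCCCCCCO[Si](c2ccccc2)(c3ccccc3)C(C)(C)C)CC1(C)CC(C)(OC)OO1
F6 | step 18 | (3R,5R)-5-[(2R)-9-(tert-butyldiphenylsilyloxy)-2-methylnonyl]-3,5-dimethyl-3-(prop-2-en-1-yl)-1,2-dioxolane | C[C@H](CCCCCCCO[Si](c2ccccc2)(c3ccccc3)C(C)(C)C)C[C@]1(C)C[C@@](C)(CC=C)OO1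
F7 | step 18 | {(3S,5R)-5-[(2R)-9-(tert-butyldiphenylsilyloxy)-2-methylnonyl]-3,5-dimethyl-1,2-dioxolan-3-yl}acetaldehyde | C[C@H](CCCCCCCO[Si](c2ccccc2)(c3ccccc3)C(C)(C)C)C[C@]1(C)C[C@@](C)(CC=O)OO1
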